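**Assumption:** the SMILES is read as ent-oritin-(4α→6)-epioritin-4α-ol, with upper unit (2S,3R,4R), 2,3-trans-3,4-cis, and lower unit (2R,3R,4R), all-cis; α/β refer to the usual flavan drawing.

## Retrosynthetic overview

1. The last bond is C4(upper)–C6(lower): an ent-oritin C4 cation (ring-A quinone methide) is captured by ring A of epioritin-4α-ol; no ring forms here.
2. The two halves are C2 epimers of one flavan-3,4-diol. The lower unit is therefore also cut at O1–C2: its ring C is opened to a ring-B quinone methide and re-closed with inversion at C2 in the same flask, so one unprotected monomer is the only late intermediate.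
3. Ring C of that monomer is cut at O1–C2 as an enantioselective 6-endo oxa-Michael closure of a 2'-hydroxychalcone (chalcone → flavanone), followed by 3-hydroxylation and C4 reduction (flavanone → dihydroflavonol → 3,4-diol).
4. The chalcone comes from gallacetophenone and 4-(benzyloxy)benzaldehyde by aldol condensation.
5. Ring order: rings A and B are bought; ring C of the monomer is closed in step 3; ring C of the lower unit is re-formed and the interflavanyl bond is then made in step 7.

## Route

Step 1
Reactants: 1 1-(2,3,4-trihydroxyphenyl)ethanone (gallacetophenone)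
Product: 2 1-[3,4-bis(benzyloxy)-2-hydroxyphenyl]ethanone
Conditions: BnBr (2.1 equiv), K2CO3 (2.2 equiv), acetone, reflux, 8 h
Reagents that add atoms: benzyl bromide, BrCc1ccccc1
Why: Williamson etherification alkylates the 4- and 3-OH while the 2-OH, locked in a hydrogen bond to the acetyl carbonyl, stays free for the later ring closure; no stereocenter is formed.

Step 2
Reactants: 2 1-[3,4-bis(benzyloxy)-2-hydroxyphenyl]ethanone; 3 4-(benzyloxy)benzaldehyde
Product: 4 (E)-1-[3,4-bis(benzyloxy)-2-hydroxyphenyl]-3-[4-(benzyloxy)phenyl]prop-2-en-1-one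
Conditions: KOH (50% aq.), EtOH, 25 °C, 36 h
Reagents that add atoms: none
Why: Claisen–Schmidt (crossed aldol) condensation of the acetophenone enolate with the non-enolisable aldehyde, then E1cB dehydration, gives only the conjugated (E)-enone; no stereocenter is formed.

Step 3
Reactants: 4 (E)-2'-hydroxychalcone
Product: 5 (2R)-7,8-bis(benzyloxy)-2-[4-(benzyloxy)phenyl]chroman-4-one
Conditions: epi-9-amino-9-deoxyquinine- or epi-9-amino-9-deoxyquinidine-derived 3,5-bis(trifluoromethyl)phenyl thiourea (10 mol%, pseudoenantiomer giving the 2R configuration), PhCl, 25 °C, 72 h; one recrystallisation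
Reagents that add atoms: none
Why: Organocatalytic enantioselective intramolecular 6-endo-trig oxa-Michael addition (the chalcone-to-flavanone ring closure), in which the quinuclidine nitrogen activates the 2'-OH and the thiourea binds the enone carbonyl so that oxygen adds to one face of C-β and sets C2 as R (2β-aryl), the sense being checked in the first run.

Step 4
Reactants: 5 (2R)-flavanone
Product: 7 (2S,3S)-7,8-bis(benzyloxy)-2-[4-(benzyloxy)phenyl]-3-hydroxychroman-4-one, via trimethylsilyl enol ether 6 (not isolated)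
Conditions: LiN(SiMe3)2, Me3SiCl (in situ quench), THF, −78 °C; then dimethyldioxirane, acetone, −40 to 0 °C; then citric acid, MeOH–H2O
Reagents that add atoms: dimethyldioxirane, CC1(C)OO1
Why: Rubottom oxidation, in which deprotonation with in situ silyl trapping at −78 °C avoids E1cB ring opening (which would racemise C2) and dimethyldioxirane epoxidises enol ether 6 on the face anti to the 2-aryl group, so that hydrolysis gives the 2,3-trans α-hydroxy ketone with C3 set as S (3α-OH).

Step 5
Reactants: 7 (2S,3S)-dihydroflavonol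
Product: 8 (2S,3R,4R)-7,8-bis(benzyloxy)-2-[4-(benzyloxy)phenyl]chromane-3,4-diol
Conditions: NaBH4, 1,4-dioxane, 25 °C
Reagents that add atoms: none
Why: Chelation-controlled (Cram-chelate) ketone reduction, in which sodium in the aprotic medium bridges the 3-oxygen and the carbonyl and hydride adds to C4 from the H-3 face, setting C4 as R (4α-OH, 3,4-cis), whereas protic solvents favour the 3,4-trans epimer by axial attack.

Step 6
Reactants: 8 tri-O-benzyl (2S,3R,4R)-diol
Product: 9 (2S,3R,4R)-2-(4-hydroxyphenyl)chromane-3,4,7,8-tetrol (ent-oritin-4α-ol)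
Conditions: H2 (1 atm), Pd(OH)2 on carbon, NaHCO3 (solid), THF–EtOAc, 25 °C; filtered under Ar and used at once
Reagents that add atoms: none
Why: Catalytic hydrogenolysis of the three aryl benzyl ethers under neutral, buffered, alcohol-free conditions leaves the benzylic C2–O and C4–OH bonds and all three stereocenters untouched.

Step 7
Reactants: 9 ent-oritin-4α-ol (two molecules)
Product: 13 ent-oritin-(4α→6)-epioritin-4α-ol, via ring-B quinone methide 10 (not isolated), via (−)-teracacidin 11 (not isolated), via ring-A quinone methide 12 (not isolated)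
Conditions: degassed aq. Na2CO3/NaHCO3 (pH 10), Ar, 0.2 M, 50 °C, to the C2-epimer equilibrium (HPLC); then HCl to pH 1, 40 °C, 24 h; Sephadex LH-20, then RP-HPLC
Reagents that add atoms: none
Why: Proposed new method: at pH 10 the 4'-phenoxide of 9 opens the O1–C2 bond to quinone methide 10 and 6-endo oxa-Michael re-closure gives the C2 epimer 11 (closest known reaction: base epimerisation of flavan-3-ols at C2), after which in acid only 9, whose 4-OH is quasi-axial and para-assisted by the 7-OH, ionises to 12 and is captured at C6 (ortho to 7-OH, para to O1) of the all-cis 11, whose quasi-equatorial 4-OH does not ionise (closest known reaction: acid-catalysed flavan-3,4-diol/flavan condensation), axial attack cis to the 3-OH setting the 4α bond alongside its 4β epimer, with C2 of the lower unit set by the re-closure and C3/C4 of both units carried over unchanged.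

## Compound list

1 | 1-(2,3,4-trihydroxyphenyl)ethanone (gallacetophenone) | CC(=O)c1ccc(O)c(O)c1O | starting material
2 | 1-[3,4-bis(benzyloxy)-2-hydroxyphenyl]ethanone | CC(=O)c1ccc(OCc2ccccc2)c(OCc2ccccc2)c1O | intermediate
3 | 4-(benzyloxy)benzaldehyde | O=Cc1ccc(OCc2ccccc2)cc1 | starting material
4 | (E)-1-[3,4-bis(benzyloxy)-2-hydroxyphenyl]-3-[4-(benzyloxy)phenyl]prop-2-en-1-one | O=C(/C=C/c1ccc(OCc2ccccc2)cc1)c1ccc(OCc2ccccc2)c(OCc2ccccc2)c1O | intermediate
5 | (2R)-7,8-bis(benzyloxy)-2-[4-(benzyloxy)phenyl]chroman-4-one (2β-aryl) | c1ccccc1COc1ccc([C@@H]2Oc3c(ccc(OCc4ccccc4)c3OCc4ccccc4)C(=O)C2)cc1 | intermediate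
6 | (2R)-7,8-bis(benzyloxy)-2-[4-(benzyloxy)phenyl]-4-(trimethylsilyloxy)-2H-chromene | c1ccccc1COc1ccc([C@@H]2Oc3c(ccc(OCc4ccccc4)c3OCc4ccccc4)C(O[Si](C)(C)C)=C2)cc1 | intermediate (not isolated)
7 | (2S,3S)-7,8-bis(benzyloxy)-2-[4-(benzyloxy)phenyl]-3-hydroxychroman-4-one (2,3-trans) | c1ccccc1COc1ccc([C@@H]2Oc3c(ccc(OCc4ccccc4)c3OCc4ccccc4)C(=O)[C@H]2O)cc1 | intermediate
8 | (2S,3R,4R)-7,8-bis(benzyloxy)-2-[4-(benzyloxy)phenyl]chromane-3,4-diol (2,3-trans-3,4-cis) | c1ccccc1COc1ccc([C@@H]2Oc3c(ccc(OCc4ccccc4)c3OCc4ccccc4)[C@@H](O)[C@H]2O)cc1 | intermediate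
9 | (2S,3R,4R)-2-(4-hydroxyphenyl)chromane-3,4,7,8-tetrol (ent-oritin-4α-ol; 2,3-trans-3,4-cis) | Oc1ccc([C@@H]2Oc3c(ccc(O)c3O)[C@@H](O)[C@H]2O)cc1 | intermediate
10 | 4-[(2S,3R)-2,3-dihydroxy-3-(2,3,4-trihydroxyphenyl)propylidene]cyclohexa-2,5-dien-1-one (ring-B quinone methide; ring C open) | Oc1c(O)c(O)ccc1[C@@H](O)[C@H](C=C1C=CC(=O)C=C1)O | intermediate (not isolated)
11 | (2R,3R,4R)-2-(4-hydroxyphenyl)chromane-3,4,7,8-tetrol ((−)-teracacidin, epioritin-4α-ol; all-cis) | Oc1ccc([C@H]2Oc3c(ccc(O)c3O)[C@@H](O)[C@H]2O)cc1 | intermediate (not isolated)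
12 | (2S,3R)-3,8-dihydroxy-2-(4-hydroxyphenyl)-2,3-dihydro-7H-chromen-7-one (ring-A quinone methide, neutral form of the C4 cation) | O=C1C=CC2=C[C@@H](O)[C@H](c3ccc(O)cc3)OC2=C1O | intermediate (not isolated)
13 | (2R,3R,4R)-6-[(2S,3R,4R)-3,7,8-trihydroxy-2-(4-hydroxyphenyl)chroman-4-yl]-2-(4-hydroxyphenyl)chromane-3,4,7,8-tetrol (ent-oritin-(4α→6)-epioritin-4α-ol) | Oc1ccc([C@H]2Oc3c(cc([C@@H]4c5ccc(O)c(O)c5O[C@@H](c5ccc(O)cc5)[C@@H]4O)c(O)c3O)[C@@H](O)[C@H]2O)cc1 | target

## Step count and risks

Total step count: 7. Longest linear sequence: 7 (fully linear).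

**Steps most likely to fail**

Step 7 (epimerisation/condensation cascade). The risks are:
- The C2 equilibrium may lie on the side of 9, so that 12 is captured mostly by 9 and gives homo-dimers and oligomers.
- The 4β (3,4-trans) epimer and the (4→5) regioisomers form alongside 13. Aryl nucleophiles usually favour 3,4-trans on 2,3-trans cations, so 13 is expected as the minor epimer, with a single-digit to low double-digit isolated yield.
- Ether-linked dimers may form; these re-ionise in acid and should drain to C–C products.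
- Ring A is sensitive to air at pH 10.

Fallback, from 9 back to 13: one batch of 9 is epimerised at pH 10 as in the first stage, but the flask is then neutralised and (−)-teracacidin 11 is isolated on Sephadex LH-20 (recovered 9 is re-epimerised). A second batch of 9 is treated with benzyl mercaptan in AcOH at 25 °C, capturing cation 12 as (2S,3S,4S)-4-(benzylsulfanyl)-2-(4-hydroxyphenyl)chromane-3,7,8-triol F1 (major 3,4-trans epimer; either epimer serves). F1 and 4 equiv of 11 are then coupled with AgBF4 in THF at 0 °C. This thiophilic activation under neutral conditions, with a fourfold excess of the only nucleophile present, removes the homo-coupling channel and gives 13 after the same chromatography.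

Step 3 (enantioselective ring closure). The electron-rich, 4-alkoxy-substituted enone cyclises slowly and reversibly, so conversion may stall and the ee may erode towards equilibrium; the facial sense must also be confirmed.

Fallback, from 4 back to 5: 4 is cyclised with NaOAc in refluxing EtOH to racemic 7,8-bis(benzyloxy)-2-[4-(benzyloxy)phenyl]chroman-4-one F2. F2 is then resolved kinetically by transfer hydrogenation with RhCl[(S,S)-TsDPEN](C5Me5) (1 mol%), HCO2H/Et3N, EtOAc, 25 °C. The (2S)-enantiomer is reduced by matched axial hydride delivery to (2S,4S)-7,8-bis(benzyloxy)-2-[4-(benzyloxy)phenyl]chroman-4-ol F3, which is separated on silica, and unreacted (2R)-flavanone 5 is recovered in high ee (at most 50% yield).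

Step 5 (3,4-cis-selective reduction). If chelation control is weak, axial hydride attack gives mainly the 3,4-trans diol. That epimer would still serve as the electrophile, but after C2 epimerisation it would give the wrong, ionisable lower unit.

Fallback, from 7 back to 9: 7 is reduced with NaBH4 in MeOH at 0 °C to the 3,4-trans diol (2S,3R,4S)-7,8-bis(benzyloxy)-2-[4-(benzyloxy)phenyl]chromane-3,4-diol F4. Hydrogenolysis as in step 6 gives (2S,3R,4S)-2-(4-hydroxyphenyl)chromane-3,4,7,8-tetrol F5 (ent-oritin-4β-ol). F5 is held in dilute aqueous AcOH (pH 3, 40 °C, at most 2 mM so that water outcompetes self-condensation), which equilibrates C4 through cation 12. Stereoelectronically favoured axial capture of water gives the 3,4-cis epimer 9, separated by RP-HPLC with recycling of F5.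

## Further compounds

F1 | step 7 | (2S,3S,4S)-4-(benzylsulfanyl)-2-(4-hydroxyphenyl)chromane-3,7,8-triol | Oc1ccc([C@@H]2Oc3c(ccc(O)c3O)[C@H](SCc3ccccc3)[C@H]2O)cc1
F2 | step 3 | racemic 7,8-bis(benzyloxy)-2-[4-(benzyloxy)phenyl]chroman-4-one | O=C1CC(c2ccc(OCc3ccccc3)cc2)Oc2c1ccc(OCc1ccccc1)c2OCc1ccccc1
F3 | step 3 | (2S,4S)-7,8-bis(benzyloxy)-2-[4-(benzyloxy)phenyl]chroman-4-ol (2,4-cis) | c1ccccc1COc1ccc([C@H]2Oc3c(ccc(OCc4ccccc4)c3OCc4ccccc4)[C@@H](O)C2)cc1
F4 | step 5 | (2S,3R,4S)-7,8-bis(benzyloxy)-2-[4-(benzyloxy)phenyl]chromane-3,4-diol (2,3-trans-3,4-trans) | c1ccccc1COc1ccc([C@@H]2Oc3c(ccc(OCc4ccccc4)c3OCc4ccccc4)[C@H](O)[C@H]2O)cc1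
F5 | step 5 | (2S,3R,4S)-2-(4-hydroxyphenyl)chromane-3,4,7,8-tetrol (ent-oritin-4β-ol) | Oc1ccc([C@@H]2Oc3c(ccc(O)c3O)[C@H](O)[C@H]2O)cc1
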